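Removing O1–O2 from the 1,2-dioxolane ring (C3, C4, C5, O1, O2) and joining C3 to C5 leaves a cyclopropane, while the acetic acid arm C2–C1 is traced back to a vinyl substituent on C3. This 1,3-dioxygenated C3–C4–C5 unit is what the key step exploits. In one operation a thiyl radical chain opens vinylcyclopropane 22 to the tertiary C5 radical, takes up triplet oxygen and forms C5–O1 and C3–O2, creating the ring and both quaternary stereocentres. Because C3 and C5 are planarised on the way, 22 (1,2-dimethyl-1-vinylcyclopropane, side chain on C5) is prepared stereorandomly from alkene 16 through a dibromocyclopropane. C11 stems from (S)-citronellol, C7 from an auxiliary-controlled alkylation.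

Key step: step 13

Remark on numbering and configuration: C1 is the carboxyl carbon and C15 the benzylic carbon; the ring is C3, C4, C5, O1 (on C5), O2 (on C3). The SMILES reads as (3R,5R,7R,11S), with the C2 arm and the C6 arm on the same ring face. The CIP labels at C7 (S in 12–15, R from 16 on) and at C3 (S in 24 and 25, R elsewhere) change only because substituent priorities change.

Remark on materials: (S)-citronellol of high enantiomeric purity is assumed. Its hydroxyethyl arm becomes C10–C9 and its alkenyl arm C12–C14, which gives 11S without any inversion.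

Step 1
Reactants: 1 (S)-citronellol
Product: 2 (3S)-3,7-dimethyloct-6-en-1-yl 4-methylbenzenesulfonate
Conditions: TsCl, Et3N, DMAP (cat.), CH2Cl2, 0 °C → rt
Reagents that add atoms: p-toluenesulfonyl chloride, Cc1ccc(cc1)S(=O)(=O)Cl
Why: Sulfonylation of a primary alcohol (tosylate formation) is routine, leaves C11 and the trisubstituted alkene untouched, and installs a group that masks the oxygen through steps 2–4 and later serves as the leaving group at C9.

Step 2
Reactants: 2 (3S)-3,7-dimethyloct-6-en-1-yl 4-methylbenzenesulfonate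
Product: 4 (3S)-3-methyl-6-oxohexyl 4-methylbenzenesulfonate, via secondary ozonide 3 (not isolated)
Conditions: O3, CH2Cl2, −78 °C; then PPh3, −78 °C → rt
Reagents that add atoms: ozone, [O-][O+]=O
Why: Ozonolysis with reductive work-up cleaves the only C=C bond at C14, the electron-poor tosyl arene and the sulfonate ester being inert to ozone at −78 °C.

Step 3
Reactants: 4 (3S)-3-methyl-6-oxohexyl 4-methylbenzenesulfonate; 5 benzyltriphenylphosphonium chloride
Product: 7 (3S)-3-methyl-7-phenylhept-6-en-1-yl 4-methylbenzenesulfonate (E/Z mixture), via benzylidenetriphenylphosphorane 6 (not isolated)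
Conditions: 5 (1.2 equiv), NaHMDS (1.15 equiv), THF, 0 °C; then 4, −78 °C → rt
Reagents that add atoms: none
Why: Wittig olefination: the semi-stabilised ylide 6, generated with a slight deficit of base, adds to the aldehyde far faster than it can be alkylated by the primary tosylate, and the E/Z outcome is irrelevant because the alkene is saturated next.

Step 4
Reactants: 7 (3S)-3-methyl-7-phenylhept-6-en-1-yl 4-methylbenzenesulfonate
Product: 8 (3S)-3-methyl-7-phenylheptyl 4-methylbenzenesulfonate
Conditions: H2 (1 atm), 10% Pd/C, EtOAc, rt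
Reagents that add atoms: none
Why: Heterogeneous catalytic hydrogenation saturates the styrene-type C14=C15 bond under conditions that leave alkyl tosylates and arenes untouched.

Step 5
Reactants: 9 (4R)-4-benzyl-3-propanoyl-1,3-oxazolidin-2-one; 10 3-bromo-2-methylprop-1-ene
Product: 12 (4R)-4-benzyl-3-[(2S)-2,4-dimethylpent-4-enoyl]-1,3-oxazolidin-2-one, via sodium (Z)-enolate 11 (not isolated)
Conditions: NaHMDS, THF, −78 °C; then 10, Bu4NI (cat.), −78 → −40 °C
Reagents that add atoms: none
Why: Evans asymmetric alkylation: the chelated (Z)-enolate 11 is attacked by the reactive allylic bromide on the face opposite the C4 benzyl group of the (R)-auxiliary, which sets C7 in the (S)-acyl configuration required for 7R in the target.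

Step 6
Reactants: 12 (4R)-4-benzyl-3-[(2S)-2,4-dimethylpent-4-enoyl]-1,3-oxazolidin-2-one
Product: 13 (2S)-2,4-dimethylpent-4-en-1-ol
Conditions: LiBH4, MeOH (1 equiv), Et2O, 0 °C
Reagents that add atoms: none
Why: Reductive cleavage of the N-acyloxazolidinone with lithium borohydride delivers the primary alcohol without enolisation, so C7 is preserved, the isolated alkene is inert and the auxiliary is recovered.

Step 7
Reactants: 13 (2S)-2,4-dimethylpent-4-en-1-ol
Product: 14 (4S)-5-bromo-2,4-dimethylpent-1-ene
Conditions: CBr4, PPh3, CH2Cl2, 0 °C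
Reagents that add atoms: carbon tetrabromide, BrC(Br)(Br)Br
Why: Appel bromination converts the primary alcohol by SN2 at C8 under neutral conditions, so that neither the adjacent C7 centre nor the acid-sensitive 1,1-disubstituted alkene is affected.

Step 8
Reactants: 14 (4S)-5-bromo-2,4-dimethylpent-1-ene; 8 (3S)-3-methyl-7-phenylheptyl 4-methylbenzenesulfonate
Product: 16 [(5S,9R)-5,9,11-trimethyldodec-11-en-1-yl]benzene, via Grignard reagent 15 (not isolated)
Conditions: 14 (1.5 equiv), Mg, I2 (trace), THF, rt → 40 °C; then 8, Li2CuCl4 (5 mol%), THF, −78 °C → rt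
Reagents that add atoms: none
Why: Copper-catalysed Grignard–alkyl tosylate cross-coupling (Li2CuCl4 catalysis) joins two primary carbons, C8 and C9, with the unhindered partner as electrophile, and touches neither C7 nor C11 nor the terminal alkene.

Step 9
Reactants: 16 [(5S,9R)-5,9,11-trimethyldodec-11-en-1-yl]benzene
Product: 17 1,1-dibromo-2-methyl-2-[(2R,6S)-2,6-dimethyl-10-phenyldecyl]cyclopropane (both C5 epimers)
Conditions: CHBr3, 50% aq NaOH, BnEt3NCl (cat.), CH2Cl2, 0 °C → rt
Reagents that add atoms: bromoform, BrC(Br)Br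
Why: Phase-transfer generation of dibromocarbene and its [2+1] cycloaddition to the electron-rich 1,1-disubstituted alkene, the only reactive site of hydrocarbon 16, builds the C3–C4–C5 ring; the new C5 centre forms as both epimers, which is of no consequence.

Step 10
Reactants: 17 1,1-dibromo-2-methyl-2-[(2R,6S)-2,6-dimethyl-10-phenyldecyl]cyclopropane
Product: 19 1-bromo-1,2-dimethyl-2-[(2R,6S)-2,6-dimethyl-10-phenyldecyl]cyclopropane (all ring isomers), via bromolithiocyclopropane 18 (not isolated)
Conditions: n-BuLi (1.05 equiv), THF, −100 °C; then MeI (excess), −100 °C → rt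
Reagents that add atoms: iodomethane, CI
Why: Bromine–lithium exchange on a gem-dibromocyclopropane gives carbenoid 18, which persists at about −100 °C long enough to be alkylated by excess iodomethane (carbenoid monoalkylation), placing the C3 methyl group; the C3 configuration is irrelevant.

Step 11
Reactants: 19 1-bromo-1,2-dimethyl-2-[(2R,6S)-2,6-dimethyl-10-phenyldecyl]cyclopropane
Product: 21 1,2-dimethyl-2-[(2R,6S)-2,6-dimethyl-10-phenyldecyl]cyclopropane-1-carbaldehyde (all ring isomers), via cyclopropyllithium 20 (not isolated)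
Conditions: t-BuLi (2.1 equiv), Et2O, −78 °C; DMF, −78 → 0 °C; then H2O
Reagents that add atoms: N,N-dimethylformamide, CN(C)C=O
Why: Bromine–lithium exchange with two equivalents of tert-butyllithium gives the tertiary cyclopropyllithium 20, which lacks a leaving group and is therefore stable at −78 °C, and its formylation with DMF (Bouveault aldehyde synthesis) introduces C2.

Step 12
Reactants: 21 1,2-dimethyl-2-[(2R,6S)-2,6-dimethyl-10-phenyldecyl]cyclopropane-1-carbaldehyde
Product: 22 1-ethenyl-1,2-dimethyl-2-[(2R,6S)-2,6-dimethyl-10-phenyldecyl]cyclopropane (all ring isomers)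
Conditions: MePPh3Br, KOt-Bu, THF, 0 °C; then 21, 0 °C → rt
Reagents that add atoms: methyltriphenylphosphonium bromide, [Br-].C[P+](c1ccccc1)(c1ccccc1)c1ccccc1
Why: Wittig methylenation of a non-enolisable aldehyde with the small unstabilised ylide tolerates the neopentyl-like environment and adds C1, completing the vinylcyclopropane.

Step 13
Reactants: 22 1-ethenyl-1,2-dimethyl-2-[(2R,6S)-2,6-dimethyl-10-phenyldecyl]cyclopropane (all ring isomers)
Product: 23 (3R,5R)-3-ethenyl-3,5-dimethyl-5-[(2R,6S)-2,6-dimethyl-10-phenyldecyl]-1,2-dioxolane (cis ring; separated from its ring isomers)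
Conditions: PhSSPh (0.2 equiv), AIBN (0.1 equiv), O2 (1 atm), hν (sunlamp, Pyrex), MeCN–CH2Cl2, −20 → 0 °C; SiO2 chromatography, normal-phase HPLC if needed
Reagents that add atoms: dioxygen, O=O
Why: Light cleaves PhSSPh to PhS•, which adds reversibly to the vinyl terminus C1; the resulting cyclopropylcarbinyl radical at C2 breaks the C3–C5 bond, the tertiary C5 radical combines with triplet O2 (C5–O1), the peroxyl radical attacks C3 of the newly formed C3=C2 allyl sulfide (C3–O2), and β-scission of C1–S regenerates both the vinyl group and PhS•, so sulfur is needed only in catalytic amount. The closest known reaction type is the thiyl- or selenyl-radical-catalysed aerobic ring expansion of vinylcyclopropanes to 3-vinyl-1,2-dioxolanes, applied here to a substrate in which C3 and C5 are both fully substituted. The dioxolane closes in the 5-exo-trig mode. C5 is fixed when O2 meets a planar radical whose only neighbour of fixed configuration is the remote C7, so no useful facial bias is expected and both C5 configurations should form, whereas C3 is fixed relative to C5 by a chair-like transition state that keeps the branched C6 arm and the C2 alkenyl arm pseudo-equatorial and thus leads to the cis ring. The step needs cleavage of C3–C5 rather than C3–C4, secured by tertiary versus primary radical stability, and cis closure, secured only by the size difference between the C6 arm and the C5 methyl group, which is why the reaction is run cold and stopped at full conversion. All isomers of 22 converge because C3 and C5 are planarised, and 23 is then separated from its (3S,5S) cis partner and from the trans pair.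

Step 14
Reactants: 23 (3R,5R)-3-ethenyl-3,5-dimethyl-5-[(2R,6S)-2,6-dimethyl-10-phenyldecyl]-1,2-dioxolane
Product: 25 2-{(3S,5R)-3,5-dimethyl-5-[(2R,6S)-2,6-dimethyl-10-phenyldecyl]-1,2-dioxolan-3-yl}ethan-1-ol, via B-alkyl-9-BBN adduct 24 (not isolated)
Conditions: 9-BBN (1.5 equiv), THF, 0 °C → rt; then 30% H2O2, 1 M NaOH, 0 °C
Reagents that add atoms: hydrogen peroxide, OO
Why: Hydroboration–oxidation: the bulky 9-BBN places boron on the unhindered terminus C1 (anti-Markovnikov), three bonds away from O2 so that no β-elimination can occur, and the di-tertiary peroxide, which has no α-hydrogen, should withstand the borane and the cold alkaline peroxide as related cyclic peroxides do; no stereocentre is involved.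

Step 15
Reactants: 25 2-{(3S,5R)-3,5-dimethyl-5-[(2R,6S)-2,6-dimethyl-10-phenyldecyl]-1,2-dioxolan-3-yl}ethan-1-ol
Product: 27 2-{(3R,5R)-3,5-dimethyl-5-[(2R,6S)-2,6-dimethyl-10-phenyldecyl]-1,2-dioxolan-3-yl}acetic acid (target), via aldehyde 26 (not isolated)
Conditions: TEMPO (0.2 equiv), PhI(OAc)2 (2.5 equiv), MeCN–H2O (1:1), rt
Reagents that add atoms: water, O
Why: Oxoammonium-mediated oxidation (TEMPO/PhI(OAc)2 in aqueous acetonitrile) carries the primary alcohol through aldehyde 26 and its hydrate to the acid under weakly acidic conditions, which avoids base-induced β-elimination of the peroxide from 26 and leaves the O–O bond, the benzylic position and all four stereocentres untouched.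

Compound list
1 | (S)-citronellol | C[C@@H](CCC=C(C)C)CCO | starting material
2 | (3S)-3,7-dimethyloct-6-en-1-yl 4-methylbenzenesulfonate | C[C@@H](CCC=C(C)C)CCOS(=O)(=O)c1ccc(C)cc1 | intermediate
3 | secondary ozonide of 2 (3,3-dimethyl-1,2,4-trioxolane, not isolated) | C[C@@H](CCC1OOC(C)(C)O1)CCOS(=O)(=O)c1ccc(C)cc1 | intermediate
4 | (3S)-3-methyl-6-oxohexyl 4-methylbenzenesulfonate | C[C@@H](CCC=O)CCOS(=O)(=O)c1ccc(C)cc1 | intermediate
5 | benzyltriphenylphosphonium chloride | [Cl-].c1ccc(cc1)C[P+](c1ccccc1)(c1ccccc1)c1ccccc1 | starting material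
6 | benzylidenetriphenylphosphorane (not isolated) | C(c1ccccc1)=P(c1ccccc1)(c1ccccc1)c1ccccc1 | intermediate
7 | (3S)-3-methyl-7-phenylhept-6-en-1-yl 4-methylbenzenesulfonate (E/Z) | C[C@@H](CCC=Cc1ccccc1)CCOS(=O)(=O)c1ccc(C)cc1 | intermediate
8 | (3S)-3-methyl-7-phenylheptyl 4-methylbenzenesulfonate | C[C@@H](CCCCc1ccccc1)CCOS(=O)(=O)c1ccc(C)cc1 | intermediate
9 | (4R)-4-benzyl-3-propanoyl-1,3-oxazolidin-2-one | CCC(=O)N1[C@H](Cc2ccccc2)COC1=O | starting material
10 | 3-bromo-2-methylprop-1-ene | C=C(C)CBr | starting material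
11 | sodium (Z)-enolate of 9 (not isolated) | C/C=C(\[O-])N1[C@H](Cc2ccccc2)COC1=O.[Na+] | intermediate
12 | (4R)-4-benzyl-3-[(2S)-2,4-dimethylpent-4-enoyl]-1,3-oxazolidin-2-one | C[C@@H](CC(C)=C)C(=O)N1[C@H](Cc2ccccc2)COC1=O | intermediate
13 | (2S)-2,4-dimethylpent-4-en-1-ol | C[C@@H](CC(C)=C)CO | intermediate
14 | (4S)-5-bromo-2,4-dimethylpent-1-ene | C[C@@H](CC(C)=C)CBr | intermediate
15 | [(2S)-2,4-dimethylpent-4-en-1-yl]magnesium bromide (not isolated) | C[C@@H](CC(C)=C)C[Mg]Br | intermediate
16 | [(5S,9R)-5,9,11-trimethyldodec-11-en-1-yl]benzene | C[C@@H](CCCCc1ccccc1)CCC[C@@H](C)CC(C)=C | intermediate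
17 | 1,1-dibromo-2-methyl-2-[(2R,6S)-2,6-dimethyl-10-phenyldecyl]cyclopropane (both C5 epimers) | C[C@@H](CCCCc1ccccc1)CCC[C@@H](C)CC1(C)CC1(Br)Br | intermediate
18 | 1-bromo-1-lithio-2-methyl-2-[(2R,6S)-2,6-dimethyl-10-phenyldecyl]cyclopropane (not isolated) | C[C@@H](CCCCc1ccccc1)CCC[C@@H](C)CC1(C)CC1([Li])Br | intermediate
19 | 1-bromo-1,2-dimethyl-2-[(2R,6S)-2,6-dimethyl-10-phenyldecyl]cyclopropane (all ring isomers) | C[C@@H](CCCCc1ccccc1)CCC[C@@H](C)CC1(C)CC1(C)Br | intermediate
20 | 1-lithio-1,2-dimethyl-2-[(2R,6S)-2,6-dimethyl-10-phenyldecyl]cyclopropane (not isolated) | C[C@@H](CCCCc1ccccc1)CCC[C@@H](C)CC1(C)CC1(C)[Li] | intermediate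
21 | 1,2-dimethyl-2-[(2R,6S)-2,6-dimethyl-10-phenyldecyl]cyclopropane-1-carbaldehyde (all ring isomers) | C[C@@H](CCCCc1ccccc1)CCC[C@@H](C)CC1(C)CC1(C)C=O | intermediate
22 | 1-ethenyl-1,2-dimethyl-2-[(2R,6S)-2,6-dimethyl-10-phenyldecyl]cyclopropane (all ring isomers) | C[C@@H](CCCCc1ccccc1)CCC[C@@H](C)CC1(C)CC1(C)C=C | intermediate
23 | (3R,5R)-3-ethenyl-3,5-dimethyl-5-[(2R,6S)-2,6-dimethyl-10-phenyldecyl]-1,2-dioxolane | C[C@@H](CCCCc1ccccc1)CCC[C@@H](C)C[C@]1(C)C[C@](C)(C=C)OO1 | intermediate
24 | 9-(2-{(3S,5R)-3,5-dimethyl-5-[(2R,6S)-2,6-dimethyl-10-phenyldecyl]-1,2-dioxolan-3-yl}ethyl)-9-borabicyclo[3.3.1]nonane (not isolated) | C[C@@H](CCCCc1ccccc1)CCC[C@@H](C)C[C@]1(C)C[C@](C)(CCB2C3CCCC2CCC3)OO1 | intermediate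
25 | 2-{(3S,5R)-3,5-dimethyl-5-[(2R,6S)-2,6-dimethyl-10-phenyldecyl]-1,2-dioxolan-3-yl}ethan-1-ol | C[C@@H](CCCCc1ccccc1)CCC[C@@H](C)C[C@]1(C)C[C@](C)(CCO)OO1 | intermediate
26 | 2-{(3R,5R)-3,5-dimethyl-5-[(2R,6S)-2,6-dimethyl-10-phenyldecyl]-1,2-dioxolan-3-yl}acetaldehyde (not isolated) | C[C@@H](CCCCc1ccccc1)CCC[C@@H](C)C[C@]1(C)C[C@](C)(CC=O)OO1 | intermediate
27 | 2-{(3R,5R)-3,5-dimethyl-5-[(2R,6S)-2,6-dimethyl-10-phenyldecyl]-1,2-dioxolan-3-yl}acetic acid | C[C@@H](CCCCc1ccccc1)CCC[C@@H](C)C[C@]1(C)C[C@](C)(CC(=O)O)OO1 | target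

Total step count: 15. Longest linear sequence: 12 steps (steps 1–4 and 8–15).

Steps most likely to fail

**Step 13.**
- What may go wrong:
  - weak discrimination between the C5 methyl group and the C6 arm in the ring-closing transition state, so that cis and trans rings form together
  - absence of any facial bias at C5
  - chain termination through hydrogen abstraction from benzylic or tertiary C–H bonds or through co-oxidation of sulfur
  - a laborious separation of four ring isomers
- Fallback (sets out from 16, returns at 25): the ring is assembled by a Lewis-acid-promoted [3+2] annulation of a peroxycarbenium ion with the alkene instead of by radical oxygenation. Commercial 3-methylbut-3-en-1-ol is silylated (TBDPSCl, imidazole, DMF) to tert-butyl[(3-methylbut-3-en-1-yl)oxy]diphenylsilane F1. Ozonolysis in MeOH–CH2Cl2 at −78 °C traps the ketone oxide as 4-[(tert-butyldiphenylsilyl)oxy]-2-methoxybutan-2-yl hydroperoxide F2, and Et3SiCl with imidazole converts it into the triethylsilyl peroxy ketal F3. With SnCl4 in CH2Cl2 at −78 °C, F3 ionises by loss of methoxide and C4 of 16 attacks the cationic carbon (the future C3). The tertiary C5 cation is then captured by the silylated peroxide oxygen with loss of the silyl group, which should give the silyl-protected dioxolane F4 as a mixture of ring isomers. TBAF in THF frees the alcohol, and 25 is separated from its ring isomers at that stage. Steps 9–14 are bypassed.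

**Step 10.**
- What may go wrong:
  - loss of LiBr from the carbenoid before it is alkylated, with ring opening to an allene or C–H insertion
  - competing alkylation by the butyl bromide formed in the exchange
- Fallback (sets out from 16, returns at 21): the methylene carbon C4 is delivered last instead of C3. Ozonolysis of 16 (O3, CH2Cl2, −78 °C; PPh3) gives (4R,8S)-4,8-dimethyl-12-phenyldodecan-2-one F5. Horner–Wadsworth–Emmons olefination with triethyl 2-phosphonopropionate (NaH, DME, reflux) gives ethyl (5R,9S)-2,3,5,9-tetramethyl-13-phenyltridec-2-enoate F6 as an E/Z mixture. DIBAL-H (CH2Cl2, −78 °C) gives (5R,9S)-2,3,5,9-tetramethyl-13-phenyltridec-2-en-1-ol F7. Hydroxyl-directed Simmons–Smith cyclopropanation (Et2Zn, CH2I2, CH2Cl2, 0 °C) gives {1,2-dimethyl-2-[(2R,6S)-2,6-dimethyl-10-phenyldecyl]cyclopropyl}methanol F8, and Dess–Martin oxidation leads to 21. Olefin geometry and ring configuration are again irrelevant.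

**Step 14.**
- What may go wrong:
  - reductive cleavage of the O–O bond by the borane
  - partial placement of boron on C2 followed by β-elimination and ring opening
- Fallback (sets out from 23, returns at 27 through 26): boron is avoided altogether. The reagent is an aldehyde-selective, nitrite-modified Wacker-type oxidation (PdCl2(PhCN)2, CuCl2, AgNO2, O2, t-BuOH–MeNO2, rt), a reaction type established for vinyl groups on quaternary carbon. It should place oxygen on C1 and give aldehyde 26, now isolated. Pinnick oxidation (NaClO2, NaH2PO4, 2-methylbut-2-ene, t-BuOH–H2O) then gives 27. No compound outside the list is made (F0).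

Further compounds
F1 | step 13 | tert-butyl[(3-methylbut-3-en-1-yl)oxy]diphenylsilane | C=C(C)CCO[Si](c1ccccc1)(c1ccccc1)C(C)(C)C
F2 | step 13 | 4-[(tert-butyldiphenylsilyl)oxy]-2-methoxybutan-2-yl hydroperoxide | COC(C)(OO)CCO[Si](c1ccccc1)(c1ccccc1)C(C)(C)C
F3 | step 13 | triethylsilyl peroxy ketal (tert-butyl{3-methoxy-3-[(triethylsilyl)peroxy]butoxy}diphenylsilane) | COC(C)(OO[Si](CC)(CC)CC)CCO[Si](c1ccccc1)(c1ccccc1)C(C)(C)C
F4 | step 13 | silyl-protected dioxolane (TBDPS ether of 25, all ring isomers) | C[C@@H](CCCCc1ccccc1)CCC[C@@H](C)CC1(C)CC(C)(CCO[Si](c2ccccc2)(c2ccccc2)C(C)(C)C)OO1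
F5 | step 10 | (4R,8S)-4,8-dimethyl-12-phenyldodecan-2-one | C[C@@H](CCCCc1ccccc1)CCC[C@@H](C)CC(C)=O
F6 | step 10 | ethyl (5R,9S)-2,3,5,9-tetramethyl-13-phenyltridec-2-enoate (E/Z) | C[C@@H](CCCCc1ccccc1)CCC[C@@H](C)CC(C)=C(C)C(=O)OCC
F7 | step 10 | (5R,9S)-2,3,5,9-tetramethyl-13-phenyltridec-2-en-1-ol (E/Z) | C[C@@H](CCCCc1ccccc1)CCC[C@@H](C)CC(C)=C(C)CO
F8 | step 10 | {1,2-dimethyl-2-[(2R,6S)-2,6-dimethyl-10-phenyldecyl]cyclopropyl}methanol (all ring isomers) | C[C@@H](CCCCc1ccccc1)CCC[C@@H](C)CC1(C)CC1(C)CO
F0 | step 14 | none | none
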